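At 40.0 s the teal and red runs cannot be told apart: product stands at 3.6% and 3.5% of the charge, a gap of 0.1 percentage points with a scatter of 0.5 points on each reading, although the red charge is 6.38 times the teal one.

| flask | substrate | remark | time |
|---|---|---|---|
| teal | 0.069 M | run made earlier |  |
| red | 0.44 M | run made earlier |  |
| beta | 0.12 M |  | 3.0 min |
| gamma | 0.25 M |  | 3.0 min |
| epsilon | 0.50 M |  | 3.0 min |

| run | time / s | product / % |
|---|---|---|
| teal | 20.0 | 2.8 |
| teal | 40.0 | 3.6 |
| teal | 60.0 | 4.9 |
| teal | 80.0 | 6.7 |
| teal | 120 | 8.4 |
| red | 10.0 | 0.4 |
| red | 25.0 | 2.3 |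
| red | 40.0 | 3.5 |
| red | 60.0 | 5.0 |
| red | 90.0 | 7.8 |
| red | 120 | 9.4 |

(readings scatter by 0.5 percentage points)

1. [product] at the end for beta, gamma, epsilon, in this order
2. how the row runs (falls, then rises / falls all the way / hardly changes / rises, then falls / rises all the way)

Two amounts carry the reckoning: the percentages of product in teal and red at 120 s, 8.4% and 9.4%. The late pair is chosen since the ratio of red to teal moves from 0.972 at 40.0 s to 1.12 there, though a gap of 1 point is still a reading with its scatter. The logarithm of that ratio over the logarithm of the ratio of the charges gives m = 0.0607. This m, the yield exponent, is the power of the charge by which percent product grows at one moment, so the apparent order in substrate is one plus m.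

The reckoning made here runs the teal percentage straight on to 3.0 min for beta and gamma and the red percentage for epsilon, and scales each by that power. It gives 0.0156 M for beta, 0.0341 M for gamma and 0.0710 M for epsilon. The forecast, which differs from this in its last two values, reads 0.016 M, 0.033 M and 0.067 M, rises all the way, with “fractional conversion independent of the charge”.

The flask gives 0.0134 M, 0.0293 M and 0.0723 M, rises all the way.

    substrate + 2 product → 3 product (k = 0.229 M⁻² s⁻¹)
    substrate → product (k = 9.70 × 10⁻⁴ s⁻¹)
    substrate ⇌ dormant form (K = 4.86, k = 0.00489 s⁻¹)

In beta at 3.00 min, product stands at 11.2% of the charge beside 50.2% dormant form and 39% substrate. Between the beta and epsilon flasks the yield exponent is 0.181. Scaled from beta with m, gamma comes to 0.0292 M, and the gamma flask holds 0.0293 M.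

The data were computed for substances that don't exist.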